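The dihydropyranone ring (O1, C2, C3, C4, C4a, C8a) is cut at O1–C2. The trans pair of oxygens on C2 and C3, held between the C4 ketone and the p-oxygenated aryl on C2, is the imprint of an (αR,βS)-chalcone epoxide opened at its benzylic carbon by the C8a phenol oxygen. In one acid-triggered operation the masked phenol is released, closes the last ring 6-endo with inversion at C2 (C3 carried over unchanged), and the remaining MOM ethers fall off. The precursor is an acyclic tris-MOM 3',5'-diprenyl epoxychalcone, set up by poly-L-leucine-catalysed nucleophilic epoxidation that ignores the prenyl olefins.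

Key step: step 6

Remark: flavonoid numbering (O1, C2, C3, C4, C4a, C5–C8, C8a; B-ring positions primed) is used for the target and its cyclised relatives, chalcone numbering (A-ring positions primed, Cα next to the ketone, Cβ benzylic) for the open-chain compounds; compounds 4 and 6 are taken as purchasable.

Step 1
Reactants: 1 2,4-dihydroxyacetophenone
Product: 2 1-(2,4-dihydroxy-3,5-diiodophenyl)ethan-1-one
Conditions: NIS (2.1 equiv), MeCN, 0 °C → rt
Reagents that add atoms: N-iodosuccinimide, O=C1CCC(=O)N1I
Why: Electrophilic aromatic iodination; C3 and C5 are each ortho/para to both hydroxyls, whereas C6 is meta to both and ortho to the acetyl group, so double iodination should stop cleanly at the 3,5-diiodide.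

Step 2
Reactants: 2 1-(2,4-dihydroxy-3,5-diiodophenyl)ethan-1-one
Product: 3 1-[3,5-diiodo-2,4-bis(methoxymethoxy)phenyl]ethan-1-one
Conditions: NaH (2.2 equiv), MOMCl (2.5 equiv), DMF, 0 °C → rt
Reagents that add atoms: chloromethyl methyl ether (MOMCl), COCCl
Why: Williamson-type O-alkylation (MOM protection) of both phenoxides; the iodine-acidified phenols are deprotonated by NaH well before the methyl ketone, and the sodium salt breaks the chelate of the 2-OH so that it is alkylated too.

Step 3
Reactants: 3 1-[3,5-diiodo-2,4-bis(methoxymethoxy)phenyl]ethan-1-one; 4 tributyl(3-methylbut-2-en-1-yl)stannane (2.6 equiv)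
Product: 5 1-[2,4-bis(methoxymethoxy)-3,5-bis(3-methylbut-2-en-1-yl)phenyl]ethan-1-one
Conditions: Pd(PPh3)4 (10 mol %), DMF, 100 °C
Reagents that add atoms: none
Why: Twofold Stille cross-coupling of the aryl iodides with the allylic stannane; C–C bond formation at the less hindered allyl terminus should give the linear prenyl groups, and the ketone and MOM ethers are inert under these neutral conditions.

Step 4
Reactants: 5 1-[2,4-bis(methoxymethoxy)-3,5-bis(3-methylbut-2-en-1-yl)phenyl]ethan-1-one; 6 4-(methoxymethoxy)benzaldehyde
Product: 7 (E)-1-[2,4-bis(methoxymethoxy)-3,5-bis(3-methylbut-2-en-1-yl)phenyl]-3-[4-(methoxymethoxy)phenyl]prop-2-en-1-one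
Conditions: KOH, EtOH/H2O, rt
Reagents that add atoms: none
Why: Claisen–Schmidt condensation (aldol addition, then E1cB dehydration) should give the thermodynamically favoured E-enone; with all phenols masked, neither oxa-Michael closure nor phenoxide deactivation of the aldehyde can interfere.

Step 5
Reactants: 7 (E)-1-[2,4-bis(methoxymethoxy)-3,5-bis(3-methylbut-2-en-1-yl)phenyl]-3-[4-(methoxymethoxy)phenyl]prop-2-en-1-one
Product: 8 [2,4-bis(methoxymethoxy)-3,5-bis(3-methylbut-2-en-1-yl)phenyl]{(2R,3S)-3-[4-(methoxymethoxy)phenyl]oxiran-2-yl}methanone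
Conditions: immobilised poly-L-leucine, urea–H2O2, DBU, THF, rt
Reagents that add atoms: urea–hydrogen peroxide, NC(N)=O.OO
Why: Juliá–Colonna epoxidation (Weitz–Scheffer conjugate addition of hydroperoxide and closure of the peroxy-enolate inside the N-terminal hydrogen-bonding turn of the helical L-peptide): the nucleophilic oxidant attacks only the electron-poor enone and not the electron-rich prenyl olefins, and the L-configured helix is the element that should deliver oxygen to the enone face giving the (2R,3S)-trans-epoxide, whose Cα becomes C3 of the target.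

Step 6
Reactants: 8 [2,4-bis(methoxymethoxy)-3,5-bis(3-methylbut-2-en-1-yl)phenyl]{(2R,3S)-3-[4-(methoxymethoxy)phenyl]oxiran-2-yl}methanone
Product: 11 Lespeflorin B2, via 2'-hydroxy epoxy ketone 9 (not isolated), via bis-MOM dihydroflavonol 10 (not isolated)
Conditions: 3 M HCl in MeOH, THF (co-solvent), 40 °C
Reagents that add atoms: none
Why: Acid-catalysed acetal cleavage removes the MOM group ortho to the ketone first (its phenol is the best leaving group and is hydrogen-bonded to the carbonyl), and the freed phenol of 9 attacks the acid-activated epoxide at the benzylic Cβ, an intramolecular epoxide opening by a phenol that is the ring-closing event of the classical epoxychalcone-to-dihydroflavonol conversion (the closure step of the Algar–Flynn–Oyamada reaction). The pyranone ring closes in the 6-endo-tet mode. C3 is the epoxide Cα, whose C–O bond is never broken, so its R configuration is carried over from step 5; C2 is set by anti (invertive) attack at Cβ, which turns the trans-epoxide into the 2,3-trans (2R,3R) product. Should the opening become SN1-like through the p-oxygenated benzylic cation, or pass through a reversible methanol or chloride adduct, the retained C3 centre should still direct closure to the diequatorial trans isomer. The step needs regioselectivity for Cβ over Cα (5-exo closure to the benzofuranone series) and over 1,2-aroyl shift, which the cation-stabilising 4-oxygenated aryl on Cβ and the deactivating carbonyl on Cα secure, and chemoselectivity against addition of the new 7-OH to the flanking prenyl olefins, which dilute acid at 40 °C should respect. The two remaining MOM ethers of 10 are then cleaved in the same pot.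

Compound list
1 | 2,4-dihydroxyacetophenone [1-(2,4-dihydroxyphenyl)ethan-1-one] | CC(=O)c1ccc(O)cc1O | starting material
2 | 1-(2,4-dihydroxy-3,5-diiodophenyl)ethan-1-one | CC(=O)c1cc(I)c(O)c(I)c1O | intermediate
3 | 1-[3,5-diiodo-2,4-bis(methoxymethoxy)phenyl]ethan-1-one | CC(=O)c1cc(I)c(OCOC)c(I)c1OCOC | intermediate
4 | tributyl(3-methylbut-2-en-1-yl)stannane (prenyltributyltin) | CCCC[Sn](CCCC)(CCCC)CC=C(C)C | starting material
5 | 1-[2,4-bis(methoxymethoxy)-3,5-bis(3-methylbut-2-en-1-yl)phenyl]ethan-1-one | CC(=O)c1cc(CC=C(C)C)c(OCOC)c(CC=C(C)C)c1OCOC | intermediate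
6 | 4-(methoxymethoxy)benzaldehyde | COCOc1ccc(C=O)cc1 | starting material
7 | (E)-1-[2,4-bis(methoxymethoxy)-3,5-bis(3-methylbut-2-en-1-yl)phenyl]-3-[4-(methoxymethoxy)phenyl]prop-2-en-1-one | COCOc1ccc(/C=C/C(=O)c2cc(CC=C(C)C)c(OCOC)c(CC=C(C)C)c2OCOC)cc1 | intermediate
8 | [2,4-bis(methoxymethoxy)-3,5-bis(3-methylbut-2-en-1-yl)phenyl]{(2R,3S)-3-[4-(methoxymethoxy)phenyl]oxiran-2-yl}methanone | O=C(c1cc(CC=C(C)C)c(OCOC)c(CC=C(C)C)c1OCOC)[C@@H]2O[C@H]2c3ccc(OCOC)cc3 | intermediate
9 | [2-hydroxy-4-(methoxymethoxy)-3,5-bis(3-methylbut-2-en-1-yl)phenyl]{(2R,3S)-3-[4-(methoxymethoxy)phenyl]oxiran-2-yl}methanone | O=C(c1cc(CC=C(C)C)c(OCOC)c(CC=C(C)C)c1O)[C@@H]2O[C@H]2c3ccc(OCOC)cc3 | intermediate (not isolated)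
10 | (2R,3R)-3-hydroxy-7-(methoxymethoxy)-2-[4-(methoxymethoxy)phenyl]-6,8-bis(3-methylbut-2-en-1-yl)-2,3-dihydro-4H-chromen-4-one | CC(C)=CCc1cc2c(c(CC=C(C)C)c1OCOC)O[C@H](c1ccc(OCOC)cc1)[C@@H](O)C2=O | intermediate (not isolated)
11 | Lespeflorin B2, (2R,3R)-3,7-dihydroxy-2-(4-hydroxyphenyl)-6,8-bis(3-methylbut-2-en-1-yl)-2,3-dihydro-4H-chromen-4-one | CC(C)=CCc1cc2c(c(CC=C(C)C)c1O)O[C@H](c1ccc(O)cc1)[C@@H](O)C2=O | target

Total step count: 6
Longest linear sequence: 6 steps (1 → 2 → 3 → 5 → 7 → 8 → 11)

Steps most likely to fail

Step 6 (key step). The very labile p-alkoxybenzylic epoxide may be opened by methanol or chloride without subsequent closure. It may also undergo 1,2-aroyl shift or 5-exo closure, and the unmasked 7-OH may add to a flanking prenyl olefin under the acid. The fallback separates opening, closure and deprotection. Setting out from 8, the epoxide would be opened at −20 °C with phenylmethanethiol and catalytic SnCl4 in CH2Cl2. This places a benzylsulfanyl group on the benzylic carbon and removes only the chelated 2'-MOM group, giving the β-benzylsulfanyl α-hydroxy ketone F1. It is drawn as the anti (inversion) adduct; its epimer at the sulfur-bearing carbon would serve equally. The thiophilic Lewis acid AgBF4 in CH2Cl2 at 0 °C would then ionise the C–S bond and let the phenol close the ring to the 2,3-trans bis-MOM dihydroflavonol. This rejoins the route at compound 10, whose two remaining MOM ethers would be removed with the methanolic HCl of step 6 at room temperature, with no epoxide left to divert.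

Step 5. Conversion may be slow and facial selectivity eroded, because the aroyl group flanked by 2'-OMOM and 3'-prenyl is twisted and bulky and may fit the peptide helix poorly. The fallback builds the epoxide by a Darzens reaction instead of oxidising the enone. Setting out from 5, the lithium enolate (LiHMDS, THF, −78 °C) would be chlorinated with p-toluenesulfonyl chloride to the α-chloro ketone F2. F2 would be condensed with aldehyde 6 under asymmetric phase-transfer Darzens conditions (cinchona-derived quaternary ammonium salt, LiOH·H2O, toluene, 0 °C). The pseudoenantiomeric catalyst series would be chosen to deliver the (2R,3S)-trans-epoxy ketone, rejoining the route at compound 8.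

Step 3. The second coupling at the iodide flanked by two MOM ethers may stall, protodeiodination may compete, and part of the allyl transfer may go through the γ-terminus to 1,1-dimethylallyl isomers. The fallback is direct nuclear prenylation without halogen or palladium. Setting out from 1, prenyl bromide (1-bromo-3-methylbut-2-ene, CC(C)=CCBr) in aqueous KOH at 0 °C → rt would C-alkylate the resorcinol-type phenoxide at C3 and C5 to give 2,4-dihydroxy-3,5-diprenylacetophenone F3. It would be separated by chromatography from mono-C-prenylated and O-prenylated material. Bis-MOM protection (MOMCl, NaH, DMF) would then rejoin the route at compound 5.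

Further compounds
F1 | step 6 | (2S,3R)-3-(benzylsulfanyl)-2-hydroxy-1-[2-hydroxy-4-(methoxymethoxy)-3,5-bis(3-methylbut-2-en-1-yl)phenyl]-3-[4-(methoxymethoxy)phenyl]propan-1-one | O=C(c1cc(CC=C(C)C)c(OCOC)c(CC=C(C)C)c1O)[C@H](O)[C@H](SCc2ccccc2)c3ccc(OCOC)cc3
F2 | step 5 | 2-chloro-1-[2,4-bis(methoxymethoxy)-3,5-bis(3-methylbut-2-en-1-yl)phenyl]ethan-1-one | O=C(CCl)c1cc(CC=C(C)C)c(OCOC)c(CC=C(C)C)c1OCOC
F3 | step 3 | 1-[2,4-dihydroxy-3,5-bis(3-methylbut-2-en-1-yl)phenyl]ethan-1-one | CC(=O)c1cc(CC=C(C)C)c(O)c(CC=C(C)C)c1O
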